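Time is the setting to choose for the next run: stop this flask at 80 s, or leave it standing?

starting material 0.050 M (fed, over 25 s); protic impurity 5.00 mM; enzyme 11 µM; time 80 s
    starting material + enzyme → target + enzyme, rate k1*[starting material]*[enzyme]/(1 + ([starting material]/Km1)) (Km1 = 26.0 mM, k1 = 3920 M⁻¹ s⁻¹)
    starting material + protic impurity → quenched substrate (k2 = 7.78 M⁻¹ s⁻¹)
    enzyme + target → enzyme + over-reaction product (k3 = 2230 M⁻¹ s⁻¹)
1. share of the starting material used up at 80 s
2. target at 80 s, in percent of the starting material charged
3. amount of target if the flask were left three thousand times as long, in percent of the starting material charged

1. Go to logarithms for the target's loss. The enzyme comes back out of steps 1 and 3 as written, so [enzyme] holds at its charge and the loss of target is pseudo-first-order, with rate constant 0.0245 s⁻¹; from it reckon 93.8 s, the decade time, meaning the time in which this step cuts [target] tenfold with nothing added.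

2. Compare the making of target: at low [starting material], step 1 has rate constant 0.0431 s⁻¹, a decade time of 53.4 s, which is shorter than the target's, so the late tail of [target] falls by the target's decade time.

3. Take off the impurity: its own clock in step 2 runs on [starting material], so with a round [starting material] of 25.0 mM its decade time is 11.8 s, shorter than the run, and its charge of 5.00 mM is smaller than the 0.050 M of starting material, so let the impurity take its full charge, which leaves 90.0% for the enzyme.

4. Let the average dose enter at mid-feed, so that it has 67.5 s in the flask, which is 0.720 decades of drain, and treat the two enzyme steps as consecutive first-order steps, leaving out the saturation term; my reckoning gives 28.5% target at 80 s.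

5. Decide: stop at 80 s, because each further decade time divides the tail tenfold, and commit to nil target after the long wait.

The forecast, a little above my target figure, gave 83% conversion, 30% target and 0% after the long wait, on the ground that “the target is drained at about 0.025 per second”.

The flask gives 30.2% target at 80 s, with 82.7% conversion and 0% after the long wait. At that same reading, over-reaction product stands at 42.5%. Use the decade time again on a flask left ten times as long: that span holds 8.53 decades for the target, and the flask then shows 0% target.

Now take the neighbour flask with 0.013 M of protic impurity: its enzyme is unchanged, so the decade time stays 93.8 s, and scaling my figure by what this impurity leaves gives 23.4% target. Computed, that neighbour flask gives 25.2%.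

(The rate constants were set for the occasion; the run is a simulation.)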